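**Plan**
- **Cuts, in retrosynthetic order:** the C6'=O of the ring B quinone (back to the 3'-phenol), the two O-benzyl groups, the enol O–Si bond, C3–C4 of ring C, and finally O1–C2. This leaves a hexasubstituted ring A acetophenone and a ring B cinnamyl carbonate.
- **Enabling feature:** C3–C4 joins the carbonyl carbon C4 on ring A to the CH2 next to C2. In the enol form it is a C3=C4 double bond inside six-membered ring C. It lies between an aryl-bound C(OSi)=CH2 unit and the vinyl group of the O1–C2 allyl ether, so it can be formed by ring-closing metathesis.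
- **Forward order:** rings A and B come from commercial arenes, three steps each. They are joined at O1–C2, ring C then closes at C3–C4, and ring B is oxidised to the quinone last.
- **Stereochemistry:** C2 (S), the only stereocentre, is set by ligand control in an iridium-catalysed branched-selective allylic etherification. No later step breaks a bond at C2, and all later steps avoid a free enolate, strong acid and light.

Key step: step 9

Assumption: the (Sa,Sc,Sc) antipode of the phosphoramidite is taken to give the (S)-ether, following the sense of induction known for heteroatom nucleophiles and cinnamyl carbonates; both antipodes are commercial, so the mirror-image ligand is used unchanged if a first run shows the opposite sense.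

**Step 1**
Reactants: 1 2',4',6'-trihydroxyacetophenone (phloroacetophenone)
Product: 2 2',4',6'-trihydroxy-3',5'-dimethylacetophenone
Conditions: MeI (2.1 equiv), NaOMe (3 equiv), MeOH, 0 °C to reflux
Reagents that add atoms: iodomethane, CI
Why: C-alkylation of an acylphloroglucinol anion, which reacts as a vinylogous triketone enolate at both free ring carbons, with MeI limited to two equivalents so that geminal methylation and dearomatisation are held back.

**Step 2**
Reactants: 2 2',4',6'-trihydroxy-3',5'-dimethylacetophenone
Product: 3 2',6'-dihydroxy-4'-methoxy-3',5'-dimethylacetophenone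
Conditions: Me2SO4 (1.0 equiv), K2CO3 (1.0 equiv), acetone, rt to reflux
Reagents that add atoms: dimethyl sulfate, COS(=O)(=O)OC
Why: Williamson O-methylation with a hard electrophile, in which the 4'-hydroxyl para to the acetyl group reacts first because it is the most acidic and is not chelated to the carbonyl.

**Step 3**
Reactants: 3 2',6'-dihydroxy-4'-methoxy-3',5'-dimethylacetophenone
Product: 4 2'-(benzyloxy)-6'-hydroxy-4'-methoxy-3',5'-dimethylacetophenone
Conditions: BnBr (1.05 equiv), K2CO3, acetone, reflux
Reagents that add atoms: benzyl bromide, BrCc1ccccc1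
Why: Williamson etherification of one of two equivalent hydroxyls, after which the remaining one is locked in a strong hydrogen bond to the carbonyl and resists a second alkylation.

**Step 4**
Reactants: 5 3-(benzyloxy)-4-methoxybenzaldehyde (commercial O-benzylisovanillin); 6 triethyl phosphonoacetate
Product: 7 ethyl (E)-3-[3-(benzyloxy)-4-methoxyphenyl]prop-2-enoate
Conditions: LiCl, DBU, MeCN, rt
Reagents that add atoms: none
Why: Horner–Wadsworth–Emmons olefination under Masamune–Roush conditions, where the stabilised phosphonate should give the (E)-cinnamate needed for a geometrically pure allyl electrophile.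

**Step 5**
Reactants: 7 ethyl (E)-3-[3-(benzyloxy)-4-methoxyphenyl]prop-2-enoate
Product: 8 (E)-3-[3-(benzyloxy)-4-methoxyphenyl]prop-2-en-1-ol
Conditions: i-Bu2AlH (2.3 equiv), CH2Cl2, −78 °C; aq. potassium sodium tartrate
Reagents that add atoms: none
Why: 1,2-reduction of an enoate by an aluminium hydride, which leaves the alkene geometry and the benzyl ether intact.

**Step 6**
Reactants: 8 (E)-3-[3-(benzyloxy)-4-methoxyphenyl]prop-2-en-1-ol
Product: 9 tert-butyl (E)-3-[3-(benzyloxy)-4-methoxyphenyl]prop-2-en-1-yl carbonate
Conditions: Boc2O, Bu4NHSO4 (cat.), 30 % aq. NaOH, CH2Cl2, 0 °C to rt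
Reagents that add atoms: di-tert-butyl dicarbonate, CC(C)(C)OC(=O)OC(=O)OC(C)(C)C
Why: phase-transfer O-acylation of a primary allylic alcohol, with the tert-butyl carbonate chosen because the tert-butoxide it later releases is too bulky to compete with a slow aryloxide nucleophile.

**Step 7**
Reactants: 4 2'-(benzyloxy)-6'-hydroxy-4'-methoxy-3',5'-dimethylacetophenone; 9 tert-butyl (E)-3-[3-(benzyloxy)-4-methoxyphenyl]prop-2-en-1-yl carbonate
Product: 11 1-[2-(benzyloxy)-6-{[(1S)-1-[3-(benzyloxy)-4-methoxyphenyl]prop-2-en-1-yl]oxy}-4-methoxy-3,5-dimethylphenyl]ethan-1-one, via lithium aryloxide 10 (not isolated)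
Conditions: 4 (1.2 equiv), LiN(SiMe3)2, THF, 0 °C; then 9, [Ir(cod)Cl]2 (2 mol %), (Sa,Sc,Sc)-N,N-bis(1-phenylethyl)dinaphtho[2,1-d:1',2'-f][1,3,2]dioxaphosphepin-4-amine (4 mol %, catalyst pre-activated with n-PrNH2), THF, rt to 40 °C
Reagents that add atoms: none
Why: iridium-catalysed asymmetric allylic etherification, in which the cyclometalated iridium–phosphoramidite ionises the linear carbonate and the aryloxide attacks the aryl-bearing allyl terminus anti to the metal, the ligand fixing the exposed allyl face so that the branched (S)-ether should form.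

**Step 8**
Reactants: 11 (S)-allyl aryl ether ketone
Product: 13 tert-butyl({1-[2-(benzyloxy)-6-{[(1S)-1-[3-(benzyloxy)-4-methoxyphenyl]prop-2-en-1-yl]oxy}-4-methoxy-3,5-dimethylphenyl]ethenyl}oxy)dimethylsilane, via potassium enolate 12 (not isolated)
Conditions: KN(SiMe3)2, THF, −78 °C; TBSCl, −78 to 0 °C; chromatography on Et3N-deactivated silica
Reagents that add atoms: tert-butyldimethylsilyl chloride, CC(C)(C)[Si](C)(C)Cl
Why: kinetic enolate formation at the only enolisable position followed by O-silylation (silyl enol ether synthesis), the Lewis-acid-free basic medium sparing the easily ionised benzylic allylic aryl ether and leaving C2 untouched.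

**Step 9**
Reactants: 13 silyl enol ether of the (S)-allyl aryl ether
Product: 14 (2S)-5-(benzyloxy)-2-[3-(benzyloxy)-4-methoxyphenyl]-4-[(tert-butyldimethylsilyl)oxy]-7-methoxy-6,8-dimethyl-2H-chromene
Conditions: second-generation Grubbs catalyst (H2IMes)(PCy3)Cl2Ru=CHPh (5–10 mol %), 1,4-benzoquinone (20 mol %), degassed toluene (0.005 M), 60 °C, argon sparge, dark
Reagents that add atoms: none
Why: The ruthenium benzylidene first exchanges with the monosubstituted vinyl group on C2, the resulting alkylidene at C3 adds across the C(OTBS)=CH2 unit with C3 bonding to C4, and cycloreversion of the ruthenacyclobutane delivers C3=C4 and Ru=CH2, which carries the chain and leaves as ethene. The closest known reaction type is silyl enol ether–ene ring-closing metathesis, which converts silyl enol ethers of 2-(N-allylamino)acetophenones into 4-silyloxy-1,2-dihydroquinolines and olefinic ketones into cyclic silyl enol ethers. Ring C closes as a six-membered ring with the new double bond endocyclic and both CH2 termini expelled, so no ring-size or alkene-geometry question arises. No stereocentre is created, and C2 sits beside the reacting vinyl group without any of its bonds being broken, so the (S) configuration from step 7 should carry over. The step needs closure to outrun ruthenium-hydride migration of the allyl double bond towards C2 (which would erase the stereocentre) and dimerisation: the flanking 3'-methyl and 6'-benzyloxy groups press the allyloxy arm and the twisted enol ether together, high dilution disfavours intermolecular metathesis, benzoquinone intercepts hydrides, and the fully substituted oxygen-bearing alkene carbon is too crowded to bind ruthenium as an inert Fischer carbene. Moderate temperature and exclusion of light guard against electrocyclic opening of the 2H-chromene, the one path by which the product itself could racemise.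

**Step 10**
Reactants: 14 (2S)-4-silyloxy-2H-chromene
Product: 15 (2S)-5-(benzyloxy)-2-[3-(benzyloxy)-4-methoxyphenyl]-7-methoxy-6,8-dimethylchroman-4-one
Conditions: HF·pyridine, pyridine, THF, 0 °C
Reagents that add atoms: none
Why: fluoride-induced cleavage of a silyl enol ether in a proton-rich medium, so that C3 is protonated at once and no enolate lives long enough to expel O1 by retro-oxa-Michael opening, which keeps C2 (S).

**Step 11**
Reactants: 15 (2S)-dibenzyl flavanone
Product: 16 (2S)-5-hydroxy-2-(3-hydroxy-4-methoxyphenyl)-7-methoxy-6,8-dimethylchroman-4-one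
Conditions: H2 (1 atm), Pd/C (10 %), EtOAc, rt, stopped after two equivalents of H2
Reagents that add atoms: none
Why: catalytic hydrogenolysis, in which the two primary O-benzyl bonds cleave well before the secondary, ring-bound C2–O1 bond or the aryl ketone, as is usual for benzyl-protected flavanones in a neutral solvent.

**Step 12**
Reactants: 16 (2S)-5,3'-dihydroxyflavanone
Product: 17 2-[(2S)-5-hydroxy-7-methoxy-6,8-dimethyl-4-oxochroman-2-yl]-5-methoxycyclohexa-2,5-diene-1,4-dione (target)
Conditions: ON(SO3K)2 (2.5 equiv), KH2PO4 buffer (pH 6), acetone–H2O, 0 °C to rt, dark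
Reagents that add atoms: potassium nitrosodisulfonate, [K+].[K+].[O]N(S(=O)(=O)[O-])S(=O)(=O)[O-]
Why: Teuber oxidation, in which one nitroxyl radical removes the ring B phenolic hydrogen and a second couples through oxygen at the free para carbon C6' before imidodisulfonate is lost to give the p-quinone, while the ring A hydroxyl is chelated to C4=O with no free ortho or para carbon and the near-neutral buffer spares C2.

**Compound list**
1 | 2',4',6'-trihydroxyacetophenone | CC(=O)c1c(O)cc(O)cc1O | starting material
2 | 2',4',6'-trihydroxy-3',5'-dimethylacetophenone | CC(=O)c1c(O)c(C)c(O)c(C)c1O | intermediate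
3 | 2',6'-dihydroxy-4'-methoxy-3',5'-dimethylacetophenone | CC(=O)c1c(O)c(C)c(OC)c(C)c1O | intermediate
4 | 2'-(benzyloxy)-6'-hydroxy-4'-methoxy-3',5'-dimethylacetophenone | CC(=O)c1c(O)c(C)c(OC)c(C)c1OCc1ccccc1 | intermediate
5 | 3-(benzyloxy)-4-methoxybenzaldehyde | COc1ccc(C=O)cc1OCc1ccccc1 | starting material
6 | triethyl phosphonoacetate | CCOC(=O)CP(=O)(OCC)OCC | starting material
7 | ethyl (E)-3-[3-(benzyloxy)-4-methoxyphenyl]prop-2-enoate | CCOC(=O)/C=C/c1ccc(OC)c(OCc2ccccc2)c1 | intermediate
8 | (E)-3-[3-(benzyloxy)-4-methoxyphenyl]prop-2-en-1-ol | OC/C=C/c1ccc(OC)c(OCc2ccccc2)c1 | intermediate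
9 | tert-butyl (E)-3-[3-(benzyloxy)-4-methoxyphenyl]prop-2-en-1-yl carbonate | CC(C)(C)OC(=O)OC/C=C/c1ccc(OC)c(OCc2ccccc2)c1 | intermediate
10 | lithium 2-acetyl-3-(benzyloxy)-5-methoxy-4,6-dimethylphenolate | [Li+].CC(=O)c1c([O-])c(C)c(OC)c(C)c1OCc1ccccc1 | intermediate (not isolated)
11 | 1-[2-(benzyloxy)-6-{[(1S)-1-[3-(benzyloxy)-4-methoxyphenyl]prop-2-en-1-yl]oxy}-4-methoxy-3,5-dimethylphenyl]ethan-1-one | COc1ccc([C@@H](Oc2c(C)c(OC)c(C)c(OCc3ccccc3)c2C(C)=O)C=C)cc1OCc1ccccc1 | intermediate
12 | potassium enolate of 11 | [K+].COc1ccc([C@@H](Oc2c(C)c(OC)c(C)c(OCc3ccccc3)c2C(=C)[O-])C=C)cc1OCc1ccccc1 | intermediate (not isolated)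
13 | tert-butyldimethylsilyl enol ether of 11 | COc1ccc([C@@H](Oc2c(C)c(OC)c(C)c(OCc3ccccc3)c2C(=C)O[Si](C)(C)C(C)(C)C)C=C)cc1OCc1ccccc1 | intermediate
14 | (2S)-5-(benzyloxy)-2-[3-(benzyloxy)-4-methoxyphenyl]-4-[(tert-butyldimethylsilyl)oxy]-7-methoxy-6,8-dimethyl-2H-chromene | COc1ccc([C@@H]2C=C(O[Si](C)(C)C(C)(C)C)c3c(OCc4ccccc4)c(C)c(OC)c(C)c3O2)cc1OCc1ccccc1 | intermediate
15 | (2S)-5-(benzyloxy)-2-[3-(benzyloxy)-4-methoxyphenyl]-7-methoxy-6,8-dimethylchroman-4-one | COc1ccc([C@@H]2CC(=O)c3c(OCc4ccccc4)c(C)c(OC)c(C)c3O2)cc1OCc1ccccc1 | intermediate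
16 | (2S)-5-hydroxy-2-(3-hydroxy-4-methoxyphenyl)-7-methoxy-6,8-dimethylchroman-4-one | COc1ccc([C@@H]2CC(=O)c3c(O)c(C)c(OC)c(C)c3O2)cc1O | intermediate
17 | 2-[(2S)-5-hydroxy-7-methoxy-6,8-dimethyl-4-oxochroman-2-yl]-5-methoxycyclohexa-2,5-diene-1,4-dione | COC1=CC(=O)C([C@@H]2CC(=O)c3c(O)c(C)c(OC)c(C)c3O2)=CC1=O | target

**Step count**
- Total step count: 12.
- Longest linear sequence: 9 (steps 1–3, then 7–12). The ring B branch, steps 4–6, is equally long.

**Steps most likely to fail**

**Step 7.**
- **Risk:** the crowded, lithium-chelated aryloxide may capture the allyl-iridium intermediate slowly. The product ether, which carries a good aryloxide leaving group on an electron-rich benzylic allylic carbon, may also ionise again. Both processes would divert material to the linear ether and wear down enantiopurity.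
- **Fallback:** the source of chirality moves from the catalyst to the electrophile. The sequence sets out from aldehyde 5 and phenol 4 and returns at 11. Vinylmagnesium bromide adds to 5 to give the racemic allylic alcohol F1. Resolution with immobilised Candida antarctica lipase B and vinyl acetate should acylate the (R)-enantiomer to the (R)-acetate F3 and leave the (S)-allylic alcohol F2. Methyl chloroformate and pyridine convert F2 into the (S)-methyl carbonate F4. Phenol 4 is turned with NaN(SiMe3)2 into the sodium aryloxide F5, which displaces the carbonate under RhCl(PPh3)3 modified with P(OMe)3 in THF at 0 °C. This enantiospecific rhodium-catalysed allylic etherification is known to accept ortho-substituted phenols and to proceed at the branched carbon with net retention, which gives 11.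

**Step 9.**
- **Risk:** the ruthenium alkylidene may stall before it engages the crowded, twisted enol ether. Double-bond migration, desilylation or dimerisation would then take over.
- **Fallback:** the C3–C4 metathesis is kept, but C4 is lowered in oxidation level so that an ordinary styrene is the partner, and the oxygen is returned afterwards. The sequence runs from 11 to 15. LiAlH4 (THF, 0 °C) reduces 11 to the secondary benzylic alcohol F6 (both carbinol epimers). The Burgess reagent dehydrates F6 to the 2-vinylaryl allyl ether F7. Diene ring-closing metathesis with (H2IMes)(PCy3)Cl2Ru=CHPh, a closure well known for 2-vinylphenyl 1-arylallyl ethers, gives the (2S)-flav-3-ene F8. Mukaiyama hydration (Mn(dpm)3, PhSiH3, O2, i-PrOH) places the hydroxyl at C4 through the benzylic radical and gives the flavan-4-ol F9 (both C4 epimers). Dess–Martin periodinane oxidises F9 to flavanone 15, where the route resumes at step 11.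

**Step 12.**
- **Risk:** radical attack may compete at the ring A phenol, ring B may be over-oxidised, and the quinone-bearing C2 may decay or epimerise during isolation.
- **Fallback:** the second quinone heteroatom is brought in as nitrogen by electrophilic substitution instead of radical oxidation. The sequence runs from 16 to 17. Nitrosation (NaNO2, aq. HCl, EtOH, 0 °C) can only strike ring B, because ring A has no free carbon. It should go para to the 3'-hydroxyl to give the 6'-nitrosophenol F10. Hydrogenation (H2, Pd/C, EtOAc) gives the 6'-aminophenol F11. FeCl3 in dilute aq. HCl at 0 °C oxidises F11 to the quinone imine F12, which hydrolyses in the same flask to target 17.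

**Further compounds**
F1 | step 7 | rac-1-[3-(benzyloxy)-4-methoxyphenyl]prop-2-en-1-ol | COc1ccc(C(O)C=C)cc1OCc1ccccc1
F2 | step 7 | (1S)-1-[3-(benzyloxy)-4-methoxyphenyl]prop-2-en-1-ol | COc1ccc([C@@H](O)C=C)cc1OCc1ccccc1
F3 | step 7 | (1R)-1-[3-(benzyloxy)-4-methoxyphenyl]prop-2-en-1-yl acetate | COc1ccc([C@H](OC(C)=O)C=C)cc1OCc1ccccc1
F4 | step 7 | (1S)-1-[3-(benzyloxy)-4-methoxyphenyl]prop-2-en-1-yl methyl carbonate | COc1ccc([C@@H](OC(=O)OC)C=C)cc1OCc1ccccc1
F5 | step 7 | sodium 2-acetyl-3-(benzyloxy)-5-methoxy-4,6-dimethylphenolate | [Na+].CC(=O)c1c([O-])c(C)c(OC)c(C)c1OCc1ccccc1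
F6 | step 9 | 1-[2-(benzyloxy)-6-{[(1S)-1-[3-(benzyloxy)-4-methoxyphenyl]prop-2-en-1-yl]oxy}-4-methoxy-3,5-dimethylphenyl]ethan-1-ol (carbinol epimers) | COc1ccc([C@@H](Oc2c(C)c(OC)c(C)c(OCc3ccccc3)c2C(C)O)C=C)cc1OCc1ccccc1
F7 | step 9 | 1-(benzyloxy)-3-{[(1S)-1-[3-(benzyloxy)-4-methoxyphenyl]prop-2-en-1-yl]oxy}-2-ethenyl-5-methoxy-4,6-dimethylbenzene | COc1ccc([C@@H](Oc2c(C)c(OC)c(C)c(OCc3ccccc3)c2C=C)C=C)cc1OCc1ccccc1
F8 | step 9 | (2S)-5-(benzyloxy)-2-[3-(benzyloxy)-4-methoxyphenyl]-7-methoxy-6,8-dimethyl-2H-chromene | COc1ccc([C@@H]2C=Cc3c(OCc4ccccc4)c(C)c(OC)c(C)c3O2)cc1OCc1ccccc1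
F9 | step 9 | (2S)-5-(benzyloxy)-2-[3-(benzyloxy)-4-methoxyphenyl]-7-methoxy-6,8-dimethylchroman-4-ol (C4 epimers) | COc1ccc([C@@H]2CC(O)c3c(OCc4ccccc4)c(C)c(OC)c(C)c3O2)cc1OCc1ccccc1
F10 | step 12 | (2S)-5-hydroxy-2-(5-hydroxy-4-methoxy-2-nitrosophenyl)-7-methoxy-6,8-dimethylchroman-4-one | COc1cc(N=O)c([C@@H]2CC(=O)c3c(O)c(C)c(OC)c(C)c3O2)cc1O
F11 | step 12 | (2S)-2-(2-amino-5-hydroxy-4-methoxyphenyl)-5-hydroxy-7-methoxy-6,8-dimethylchroman-4-one | COc1cc(N)c([C@@H]2CC(=O)c3c(O)c(C)c(OC)c(C)c3O2)cc1O
F12 | step 12 | (2S)-5-hydroxy-2-(6-imino-4-methoxy-3-oxocyclohexa-1,4-dien-1-yl)-7-methoxy-6,8-dimethylchroman-4-one | COC1=CC(=N)C([C@@H]2CC(=O)c3c(O)c(C)c(OC)c(C)c3O2)=CC1=O
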